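**Retrosynthetic overview**
- The route rests on the vicinal, trans C3–CH3 and C4–CH3 groups of the tetrahydrofuran, which sit on the chain C2–C3–C4–C5 whose ends C2 and C5 carry the aryl groups and can be ketone carbons.
- The two arms come off last: both aryl–O–CH(CH3) bonds by SN2 of the core bisphenol with an (S)-α-tosyloxy ketone (from ethyl (S)-lactate and 4-bromoveratrole), then carbonyl reduction.
- The tetrahydrofuran is the only ring formed (step 9, after the key step): O1–C5 by 5-exo-tet SN2 with inversion in a (1S,4R)-1,4-diol monomesylate, whose carbinols come from two oxazaborolidine reductions of a 1,4-diketone.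
- The diketone comes from copper-catalysed asymmetric conjugate methylation of a symmetric (E)-1,4-diaryl-enedione, followed by methylation of the enolate (C3–CH3 and C4–CH3 bonds).
- The enedione comes from a Wittig union of an arylglyoxal and an acyl ylide, both made from O-tosylated acetovanillone.

Key step: step 6

Assumption: the aryl group acts as the large substituent in the oxazaborolidine reductions, and the ferrocenyl diphosphine is defined as the enantiomer that gives the (2R) centre of 12; the sense of induction is to be established on a first run.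

**Step 1**
Reactants: 1 acetovanillone; 2 p-toluenesulfonyl chloride
Product: 3 4-acetyl-2-methoxyphenyl 4-methylbenzenesulfonate
Conditions: TsCl, Et3N, 4-(dimethylamino)pyridine (cat.), CH2Cl2, 0 °C → rt
Reagents that add atoms: p-toluenesulfonyl chloride (2), Cc1ccc(cc1)S(=O)(=O)Cl
Why: O-sulfonylation of the phenol; the electron-withdrawing tosylate survives all later steps up to step 10 and makes the benzylic carbons reluctant to ionise, which the SN2 ring closure needs.

**Step 2**
Reactants: 3 4-acetyl-2-methoxyphenyl 4-methylbenzenesulfonate (one portion)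
Product: 4 (3-methoxy-4-tosyloxyphenyl)glyoxal
Conditions: SeO2 (1.2 equiv), 1,4-dioxane/H2O, reflux; filtration; azeotropic drying (toluene)
Reagents that add atoms: selenium dioxide, O=[Se]=O
Why: Riley oxidation of the aryl methyl ketone to the arylglyoxal; the sulfonate ester and the deactivated arene should be inert.

**Step 3**
Reactants: 3 4-acetyl-2-methoxyphenyl 4-methylbenzenesulfonate (second portion)
Product: 5 2-bromo-1-(3-methoxy-4-tosyloxyphenyl)ethanone
Conditions: CuBr2 (2.0 equiv), EtOAc/CHCl3, reflux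
Reagents that add atoms: copper dibromide, Br[Cu]Br
Why: α-bromination of the enolisable methyl ketone by CuBr2, which is selective for monobromination and leaves the acyl- and sulfonyloxy-deactivated ring alone.

**Step 4**
Reactants: 5 2-bromo-1-(3-methoxy-4-tosyloxyphenyl)ethanone
Product: 7 1-(3-methoxy-4-tosyloxyphenyl)-2-(triphenylphosphoranylidene)ethanone, via phosphonium bromide 6 (not isolated)
Conditions: PPh3, toluene, rt → 60 °C; then aq Na2CO3, CH2Cl2, rt
Reagents that add atoms: triphenylphosphine, c1ccc(cc1)P(c1ccccc1)c1ccccc1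
Why: SN2 quaternisation of the phosphine by the phenacyl bromide, then deprotonation of the acidic phosphonium salt by mild aqueous base, gives the stabilised acyl ylide without touching the aryl tosylate.

**Step 5**
Reactants: 4 (3-methoxy-4-tosyloxyphenyl)glyoxal; 7 1-(3-methoxy-4-tosyloxyphenyl)-2-(triphenylphosphoranylidene)ethanone
Product: 8 (E)-1,4-bis(3-methoxy-4-tosyloxyphenyl)but-2-ene-1,4-dione
Conditions: CH2Cl2, rt
Reagents that add atoms: none
Why: Wittig olefination of the aldehyde carbonyl of the glyoxal by the stabilised ylide, which is E-selective and leaves the less electrophilic ketone carbonyl alone.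

**Step 6**
Reactants: 8 (E)-1,4-bis(3-methoxy-4-tosyloxyphenyl)but-2-ene-1,4-dione; 9 methylmagnesium bromide; 10 iodomethane
Product: 12 (2R,3R)-1,4-bis(3-methoxy-4-tosyloxyphenyl)-2,3-dimethylbutane-1,4-dione, via magnesium enolate 11 (not isolated)
Conditions: CuBr·SMe2 (5 mol %), 1-[2-(diphenylphosphino)ferrocenyl]ethyldicyclohexylphosphine [Josiphos] (6 mol %, its enantiomer chosen for the (2R) centre of 12), MeMgBr (1.2 equiv), t-BuOMe/CH2Cl2, −78 °C, slow addition of 8; then MeI (10 equiv), DMPU, −78 → −20 °C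
Reagents that add atoms: methylmagnesium bromide (9), C[Mg]Br; iodomethane (10), CI
Why: The monovalent copper–diphosphine complex is transmetallated by MeMgBr to a chiral methylcopper species that binds one enantioface of the doubly activated alkene and transfers methyl to C2, leaving the (Z)-magnesium enolate 11 across C3–C4, which MeI (activated by DMPU) then C-methylates by SN2. The closest known reaction type is the copper/ferrocenyl-diphosphine-catalysed asymmetric conjugate addition of Grignard reagents to acyclic aryl enones with alkylative trapping of the magnesium enolate. No ring is closed. The C2 stereocentre is set by the ligand through enantioface selection; the C3 stereocentre is set by C2, because allylic 1,3-strain puts the C2–H in the enolate plane and MeI enters anti to the aroyl group (the alternative seven-membered magnesium chelate exposes the same face), which gives the C2-symmetric (2R,3R) diketone and not the meso isomer. The two alkene carbons of 8 are equivalent, so regiochemistry is not an issue. The step needs 1,4- over 1,2-addition, secured by the copper catalyst at −78 °C, and C-methylation ahead of proton transfer from the acidic C2–H or Michael addition of 11 to 8, secured by slow addition of 8, low temperature, excess MeI and DMPU.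

**Step 7**
Reactants: 12 (2R,3R)-1,4-bis(3-methoxy-4-tosyloxyphenyl)-2,3-dimethylbutane-1,4-dione
Product: 13 (2R,3R,4R)-4-hydroxy-1,4-bis(3-methoxy-4-tosyloxyphenyl)-2,3-dimethylbutan-1-one
Conditions: 1-methyl-3,3-diphenyltetrahydro-1H,3H-pyrrolo[1,2-c][1,3,2]oxazaborole [Me-CBS] (0.2 equiv, of the handedness that delivers the (R)-carbinol), BH3·SMe2 (0.55 equiv, slow addition), THF, −20 °C, stopped near half conversion; MeOH; unreacted 12 recycled
Reagents that add atoms: none
Why: Corey–Bakshi–Shibata reduction in which the oxazaborolidine gives the (R)-carbinol, the same face that the Felkin–Anh model favours for the adjacent (R)-methine, so C4 is set in the matched sense; sub-stoichiometric borane and partial conversion hold the reaction at one of the two homotopic carbonyls.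

**Step 8**
Reactants: 13 (2R,3R,4R)-4-hydroxy-1,4-bis(3-methoxy-4-tosyloxyphenyl)-2,3-dimethylbutan-1-one
Product: 14 (1R,2R,3R)-1,4-bis(3-methoxy-4-tosyloxyphenyl)-2,3-dimethyl-4-oxobutyl methanesulfonate
Conditions: MsCl, Et3N, CH2Cl2, −20 °C; cold work-up, used at once
Reagents that add atoms: methanesulfonyl chloride, CS(=O)(=O)Cl
Why: O-mesylation with retention at carbon; the para-tosyloxy group slows ionisation of the benzylic mesylate, so it should survive until the next step.

**Step 9**
Reactants: 14 (1R,2R,3R)-1,4-bis(3-methoxy-4-tosyloxyphenyl)-2,3-dimethyl-4-oxobutyl methanesulfonate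
Product: 16 (2S,3R,4R,5S)-2,5-bis(3-methoxy-4-tosyloxyphenyl)-3,4-dimethyltetrahydrofuran, via hydroxy mesylate 15 (not isolated)
Conditions: 1-methyl-3,3-diphenyltetrahydro-1H,3H-pyrrolo[1,2-c][1,3,2]oxazaborole [Me-CBS] (1.0 equiv, of the handedness that delivers the (S)-carbinol), BH3·SMe2, THF, −20 °C; MeOH, concentrate; then NaH, THF, 0 °C → rt
Reagents that add atoms: none
Why: Corey–Bakshi–Shibata reduction with the catalyst enantiomeric to that of step 7, used stoichiometrically, sets the (S)-carbinol under reagent control against the Felkin–Anh preference; its alkoxide then closes the ring by 5-exo-tet Williamson SN2 displacement of mesylate with inversion at the other benzylic carbon, giving the 2,3-cis-3,4-trans-4,5-cis tetrahydrofuran.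

**Step 10**
Reactants: 16 (2S,3R,4R,5S)-2,5-bis(3-methoxy-4-tosyloxyphenyl)-3,4-dimethyltetrahydrofuran
Product: 17 (2S,3R,4R,5S)-2,5-bis(4-hydroxy-3-methoxyphenyl)-3,4-dimethyltetrahydrofuran
Conditions: KOH, MeOH/THF/H2O, 50 °C; then 1 M HCl to pH 5
Reagents that add atoms: none
Why: Alkaline cleavage of the aryl sulfonate esters at the S–O bond frees both phenols; the ring stereocentres carry no acidic hydrogen, and the moderate temperature is meant to avoid quinone-methide ring opening.

**Step 11**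
Reactants: 18 ethyl (S)-lactate
Product: 19 (S)-2-hydroxy-N-methoxy-N-methylpropanamide
Conditions: MeNH(OMe)·HCl, i-PrMgCl, THF, −20 → 0 °C; aq NH4Cl
Reagents that add atoms: N,O-dimethylhydroxylamine hydrochloride, CNOC.Cl
Why: Aminolysis of the ester by the magnesium amide of N,O-dimethylhydroxylamine gives the Weinreb amide; the stereocentre, as its magnesium alkoxide, is not enolised.

**Step 12**
Reactants: 19 (S)-2-hydroxy-N-methoxy-N-methylpropanamide; 20 4-bromoveratrole
Product: 22 (S)-1-(3,4-dimethoxyphenyl)-2-hydroxypropan-1-one, via arylmagnesium bromide 21 (not isolated)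
Conditions: 20, Mg, THF, rt → 40 °C; then 19 (0.4 equiv relative to 21), THF, −20 → 0 °C; 1 M HCl, 0 °C
Reagents that add atoms: none
Why: Grignard formation and Weinreb ketone synthesis: the first equivalent of 21 deprotonates the hydroxyl and the second adds to give a chelated tetrahedral intermediate that releases the ketone only on work-up, with the stereocentre untouched.

**Step 13**
Reactants: 22 (S)-1-(3,4-dimethoxyphenyl)-2-hydroxypropan-1-one; 2 p-toluenesulfonyl chloride
Product: 23 (S)-1-(3,4-dimethoxyphenyl)-1-oxopropan-2-yl 4-methylbenzenesulfonate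
Conditions: TsCl, Et3N, 4-(dimethylamino)pyridine (cat.), CH2Cl2, 0 °C
Reagents that add atoms: p-toluenesulfonyl chloride (2), Cc1ccc(cc1)S(=O)(=O)Cl
Why: O-tosylation of the secondary alcohol with retention at carbon; the low temperature limits enolisation of the α-oxygenated ketone.

**Step 14**
Reactants: 17 (2S,3R,4R,5S)-2,5-bis(4-hydroxy-3-methoxyphenyl)-3,4-dimethyltetrahydrofuran; 23 (S)-1-(3,4-dimethoxyphenyl)-1-oxopropan-2-yl 4-methylbenzenesulfonate (2.3 equiv)
Product: 24 (2R,2'R)-2,2'-{[(2S,3R,4R,5S)-3,4-dimethyltetrahydrofuran-2,5-diyl]bis(2-methoxy-4,1-phenyleneoxy)}bis[1-(3,4-dimethoxyphenyl)propan-1-one]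
Conditions: K2CO3, DMF, rt
Reagents that add atoms: none
Why: Double Williamson etherification: each phenoxide displaces the carbonyl-activated secondary tosylate by SN2 with inversion, turning the (S)-centres of 23 into the (R)-configured aryloxy carbons.

**Step 15**
Reactants: 24 the bis(α-aryloxy ketone) from step 14
Product: 25 manassantin A
Conditions: Me4NBH4, MeOH/CH2Cl2, −20 → 0 °C
Reagents that add atoms: none
Why: Borohydride reduction with a non-coordinating counter-ion excludes chelation, so hydride should add by the polar Felkin–Anh model (aryloxy group anti to the incoming hydride) and give the threo (1R,2R) arrangement at both arms.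

**Compound list**
1 | acetovanillone | CC(=O)c1ccc(O)c(OC)c1 | starting material
2 | p-toluenesulfonyl chloride | Cc1ccc(cc1)S(=O)(=O)Cl | starting material
3 | 4-acetyl-2-methoxyphenyl 4-methylbenzenesulfonate | CC(=O)c1ccc(OS(=O)(=O)c2ccc(C)cc2)c(OC)c1 | intermediate
4 | (3-methoxy-4-tosyloxyphenyl)glyoxal | O=CC(=O)c1ccc(OS(=O)(=O)c2ccc(C)cc2)c(OC)c1 | intermediate
5 | 2-bromo-1-(3-methoxy-4-tosyloxyphenyl)ethanone | BrCC(=O)c1ccc(OS(=O)(=O)c2ccc(C)cc2)c(OC)c1 | intermediate
6 | [2-(3-methoxy-4-tosyloxyphenyl)-2-oxoethyl]triphenylphosphonium bromide | [Br-].O=C(C[P+](c1ccccc1)(c1ccccc1)c1ccccc1)c1ccc(OS(=O)(=O)c2ccc(C)cc2)c(OC)c1 | intermediate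
7 | 1-(3-methoxy-4-tosyloxyphenyl)-2-(triphenylphosphoranylidene)ethanone | O=C(C=P(c1ccccc1)(c1ccccc1)c1ccccc1)c1ccc(OS(=O)(=O)c2ccc(C)cc2)c(OC)c1 | intermediate
8 | (E)-1,4-bis(3-methoxy-4-tosyloxyphenyl)but-2-ene-1,4-dione | COc1cc(ccc1OS(=O)(=O)c2ccc(C)cc2)C(=O)/C=C/C(=O)c3ccc(OS(=O)(=O)c4ccc(C)cc4)c(OC)c3 | intermediate
9 | methylmagnesium bromide | C[Mg]Br | starting material
10 | iodomethane | CI | starting material
11 | bromomagnesium (R,Z)-enolate of 2-methyl-1,4-bis(3-methoxy-4-tosyloxyphenyl)butane-1,4-dione | COc1cc(ccc1OS(=O)(=O)c2ccc(C)cc2)C(=O)[C@H](C)/C=C(\O[Mg]Br)c3ccc(OS(=O)(=O)c4ccc(C)cc4)c(OC)c3 | intermediate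
12 | (2R,3R)-1,4-bis(3-methoxy-4-tosyloxyphenyl)-2,3-dimethylbutane-1,4-dione | COc1cc(ccc1OS(=O)(=O)c2ccc(C)cc2)C(=O)[C@H](C)[C@@H](C)C(=O)c3ccc(OS(=O)(=O)c4ccc(C)cc4)c(OC)c3 | intermediate
13 | (2R,3R,4R)-4-hydroxy-1,4-bis(3-methoxy-4-tosyloxyphenyl)-2,3-dimethylbutan-1-one | COc1cc(ccc1OS(=O)(=O)c2ccc(C)cc2)C(=O)[C@H](C)[C@@H](C)[C@@H](O)c3ccc(OS(=O)(=O)c4ccc(C)cc4)c(OC)c3 | intermediate
14 | (1R,2R,3R)-1,4-bis(3-methoxy-4-tosyloxyphenyl)-2,3-dimethyl-4-oxobutyl methanesulfonate | COc1cc(ccc1OS(=O)(=O)c2ccc(C)cc2)C(=O)[C@H](C)[C@@H](C)[C@@H](OS(C)(=O)=O)c3ccc(OS(=O)(=O)c4ccc(C)cc4)c(OC)c3 | intermediate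
15 | (1R,2R,3R,4S)-4-hydroxy-1,4-bis(3-methoxy-4-tosyloxyphenyl)-2,3-dimethylbutyl methanesulfonate | COc1cc(ccc1OS(=O)(=O)c2ccc(C)cc2)[C@@H](O)[C@H](C)[C@@H](C)[C@@H](OS(C)(=O)=O)c3ccc(OS(=O)(=O)c4ccc(C)cc4)c(OC)c3 | intermediate
16 | (2S,3R,4R,5S)-2,5-bis(3-methoxy-4-tosyloxyphenyl)-3,4-dimethyltetrahydrofuran | COc1cc(ccc1OS(=O)(=O)c2ccc(C)cc2)[C@H]3O[C@H](c4ccc(OS(=O)(=O)c5ccc(C)cc5)c(OC)c4)[C@H](C)[C@H]3C | intermediate
17 | (2S,3R,4R,5S)-2,5-bis(4-hydroxy-3-methoxyphenyl)-3,4-dimethyltetrahydrofuran | COc1cc(ccc1O)[C@H]2O[C@H](c3ccc(O)c(OC)c3)[C@H](C)[C@H]2C | intermediate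
18 | ethyl (S)-lactate | CCOC(=O)[C@H](C)O | starting material
19 | (S)-2-hydroxy-N-methoxy-N-methylpropanamide | CON(C)C(=O)[C@H](C)O | intermediate
20 | 4-bromoveratrole | COc1ccc(Br)cc1OC | starting material
21 | (3,4-dimethoxyphenyl)magnesium bromide | COc1ccc([Mg]Br)cc1OC | intermediate
22 | (S)-1-(3,4-dimethoxyphenyl)-2-hydroxypropan-1-one | COc1ccc(cc1OC)C(=O)[C@H](C)O | intermediate
23 | (S)-1-(3,4-dimethoxyphenyl)-1-oxopropan-2-yl 4-methylbenzenesulfonate | COc1ccc(cc1OC)C(=O)[C@H](C)OS(=O)(=O)c1ccc(C)cc1 | intermediate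
24 | (2R,2'R)-2,2'-{[(2S,3R,4R,5S)-3,4-dimethyltetrahydrofuran-2,5-diyl]bis(2-methoxy-4,1-phenyleneoxy)}bis[1-(3,4-dimethoxyphenyl)propan-1-one] | COc1ccc(C(=O)[C@@H](C)Oc2ccc([C@H]3O[C@H](c4ccc(O[C@H](C)C(=O)c5ccc(OC)c(OC)c5)c(OC)c4)[C@H](C)[C@H]3C)cc2OC)cc1OC | intermediate
25 | manassantin A | COc1ccc([C@@H](O)[C@@H](C)Oc2ccc([C@H]3O[C@H](c4ccc(O[C@H](C)[C@H](O)c5ccc(OC)c(OC)c5)c(OC)c4)[C@H](C)[C@H]3C)cc2OC)cc1OC | target

**Step count**
Total steps: 15. Longest linear sequence: 11 (steps 1, 3, 4, 5, 6, 7, 8, 9, 10, 14, 15).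

**Steps most likely to fail**

1. Step 6. The magnesium enolate may transfer the acidic C2 proton, or add to unreacted enedione, faster than it is C-methylated, and direct carbonyl addition of the Grignard reagent may compete. The result would be loss of enantiopurity at C2, the gem-dimethyl regioisomer, or oligomers. Fallback, from 8 back to 12: the same copper-catalysed conjugate methylation is run with chlorotrimethylsilane present at −78 °C, so the enolate is silylated as it forms and can be isolated as (R,Z)-2-methyl-1,4-bis(3-methoxy-4-tosyloxyphenyl)-4-(trimethylsilyloxy)but-3-en-1-one F1. In a separate operation the enolate is released from F1 with tris(dimethylamino)sulfonium difluorotrimethylsilicate in THF at −78 °C in the presence of excess MeI. This regiospecific fluoride-mediated alkylation of the silyl enol ether gives 12 under the same allylic-strain control.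

2. Step 9. Hydride delivery under catalyst control has to override the Felkin–Anh bias of the adjacent methine and may be poorly face-selective, and the crowded closure may give elimination instead of substitution. Fallback, from 13 back to 16, in which both carbinols are made in the matched sense and one is inverted separately: Mitsunobu reaction of 13 (PPh3, diisopropyl azodicarboxylate, 4-nitrobenzoic acid, THF) gives the inverted ester (1S,2R,3R)-1,4-bis(3-methoxy-4-tosyloxyphenyl)-2,3-dimethyl-4-oxobutyl 4-nitrobenzoate F6. Matched reduction of the remaining ketone with the oxazaborolidine of the required handedness and BH3·SMe2 gives (1S,2R,3R,4R)-4-hydroxy-1,4-bis(3-methoxy-4-tosyloxyphenyl)-2,3-dimethylbutyl 4-nitrobenzoate F7. Mesylation (MsCl, Et3N) gives (1S,2R,3R,4R)-4-(methylsulfonyloxy)-1,4-bis(3-methoxy-4-tosyloxyphenyl)-2,3-dimethylbutyl 4-nitrobenzoate F8. K2CO3 in MeOH at rt then removes the ester, and the freed alkoxide displaces the mesylate with inversion to give 16.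

3. Step 7. The catalyst cannot tell the first carbonyl from the second, so over-reduction to the C2-symmetric diol and incomplete conversion will accompany the wanted mono-reduction. Fallback, from 12 back to 16, which accepts full reduction and replaces steps 7 to 9 by a double inversion: excess BH3·SMe2 with the matched oxazaborolidine enantiomer gives (1R,2R,3R,4R)-1,4-bis(3-methoxy-4-tosyloxyphenyl)-2,3-dimethylbutane-1,4-diol F2. SOCl2 and Et3N give the cyclic sulfite (4R,5R,6R,7R)-4,7-bis(3-methoxy-4-tosyloxyphenyl)-5,6-dimethyl-1,3,2-dioxathiepane 2-oxide F3. RuCl3 hydrate (cat.) with NaIO4 in MeCN/H2O at 0 °C gives the cyclic sulfate (4R,5R,6R,7R)-4,7-bis(3-methoxy-4-tosyloxyphenyl)-5,6-dimethyl-1,3,2-dioxathiepane 2,2-dioxide F4. Caesium benzoate in DMF opens F4 by SN2 with inversion at one of its two equivalent carbons to give caesium (1R,2R,3R,4S)-4-benzoyloxy-1,4-bis(3-methoxy-4-tosyloxyphenyl)-2,3-dimethylbutyl sulfate F5. NaOMe in MeOH removes the benzoate, and the alkoxide displaces the sulfate monoester with a second inversion to give 16. This sequence has no statistical step and no mismatched reduction.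

**Further compounds**
F1 | step 6 | (R,Z)-2-methyl-1,4-bis(3-methoxy-4-tosyloxyphenyl)-4-(trimethylsilyloxy)but-3-en-1-one | COc1cc(ccc1OS(=O)(=O)c2ccc(C)cc2)C(=O)[C@H](C)/C=C(\O[Si](C)(C)C)c3ccc(OS(=O)(=O)c4ccc(C)cc4)c(OC)c3
F2 | step 7 | (1R,2R,3R,4R)-1,4-bis(3-methoxy-4-tosyloxyphenyl)-2,3-dimethylbutane-1,4-diol | COc1cc(ccc1OS(=O)(=O)c2ccc(C)cc2)[C@H](O)[C@H](C)[C@@H](C)[C@@H](O)c3ccc(OS(=O)(=O)c4ccc(C)cc4)c(OC)c3
F3 | step 7 | (4R,5R,6R,7R)-4,7-bis(3-methoxy-4-tosyloxyphenyl)-5,6-dimethyl-1,3,2-dioxathiepane 2-oxide | COc1cc(ccc1OS(=O)(=O)c2ccc(C)cc2)[C@H](OS(=O)O5)[C@H](C)[C@@H](C)[C@@H]5c3ccc(OS(=O)(=O)c4ccc(C)cc4)c(OC)c3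
F4 | step 7 | (4R,5R,6R,7R)-4,7-bis(3-methoxy-4-tosyloxyphenyl)-5,6-dimethyl-1,3,2-dioxathiepane 2,2-dioxide | COc1cc(ccc1OS(=O)(=O)c2ccc(C)cc2)[C@H](OS(=O)(=O)O5)[C@H](C)[C@@H](C)[C@@H]5c3ccc(OS(=O)(=O)c4ccc(C)cc4)c(OC)c3
F5 | step 7 | caesium (1R,2R,3R,4S)-4-benzoyloxy-1,4-bis(3-methoxy-4-tosyloxyphenyl)-2,3-dimethylbutyl sulfate | COc1cc(ccc1OS(=O)(=O)c2ccc(C)cc2)[C@H](OS(=O)(=O)[O-])[C@H](C)[C@@H](C)[C@H](OC(=O)c5ccccc5)c3ccc(OS(=O)(=O)c4ccc(C)cc4)c(OC)c3.[Cs+]
F6 | step 9 | (1S,2R,3R)-1,4-bis(3-methoxy-4-tosyloxyphenyl)-2,3-dimethyl-4-oxobutyl 4-nitrobenzoate | COc1cc(ccc1OS(=O)(=O)c2ccc(C)cc2)C(=O)[C@H](C)[C@@H](C)[C@H](OC(=O)c5ccc(cc5)[N+](=O)[O-])c3ccc(OS(=O)(=O)c4ccc(C)cc4)c(OC)c3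
F7 | step 9 | (1S,2R,3R,4R)-4-hydroxy-1,4-bis(3-methoxy-4-tosyloxyphenyl)-2,3-dimethylbutyl 4-nitrobenzoate | COc1cc(ccc1OS(=O)(=O)c2ccc(C)cc2)[C@H](O)[C@H](C)[C@@H](C)[C@H](OC(=O)c5ccc(cc5)[N+](=O)[O-])c3ccc(OS(=O)(=O)c4ccc(C)cc4)c(OC)c3
F8 | step 9 | (1S,2R,3R,4R)-4-(methylsulfonyloxy)-1,4-bis(3-methoxy-4-tosyloxyphenyl)-2,3-dimethylbutyl 4-nitrobenzoate | COc1cc(ccc1OS(=O)(=O)c2ccc(C)cc2)[C@H](OS(C)(=O)=O)[C@H](C)[C@@H](C)[C@H](OC(=O)c5ccc(cc5)[N+](=O)[O-])c3ccc(OS(=O)(=O)c4ccc(C)cc4)c(OC)c3
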